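(All runs come from a simulation on assumed constants, noise included.)

A first-order step turns the same fraction of what stands in a given time, whatever the amount. So if D goes to G by such steps, each portion of D works on its own, and G at any moment is the sum of what each portion has given at its age (superposition). The question is whether that holds here.

| flask | D | X | remark | time |
|---|---|---|---|---|
| oak | 0.29 M (in portions, 3) | 0.10 M | run made earlier; portions every 30 s |  |
| west | 0.20 M (in portions, 3) | 0.100 M | the portions of D follow each other after 30 s, the first at the start | 2.5 min |
| north-east | 0.40 M (in portions, 3) | 0.100 M | the portions of D follow each other after 30 s, the first at the start | 2.5 min |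
| south | 0.80 M (in portions, 3) | 0.100 M | the portions of D follow each other after 30 s, the first at the start | 2.5 min |
| north | 1.5 M (in portions, 3) | 0.100 M | the portions of D follow each other after 30 s, the first at the start | 2.5 min |
| east | 3.0 M (in portions, 3) | 0.100 M | the portions of D follow each other after 30 s, the first at the start | 2.5 min |

oak run (percent of the D charged)

| time / s | G / % |
|---|---|
| 10.0 | 3.2 |
| 12.0 | 3.3 |
| 20.0 | 2.5 |
| 40.0 | 6.3 |
| 80.0 | 6.7 |

(scatter of a reading: 0.5 percentage points)

- "hardly changes" means that all values lie within two and a half points (for a concentration: within two and a half percent of the largest)

- amount of G at the end, in percent of the D charged for west, north-east, south, north, east, in this order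
- how that number moves from the first to the last of them (falls, then rises / rises all the way / hardly changes / falls all the way / rises, then falls)

I call portion yield the G that one portion has given, in percent of that portion. In the oak run the readings from 10.0 s to 20.0 s come before the second portion, so their mean, multiplied by 3, gives a young yield of 9.00 %. At 80.0 s the newest portion is 20.0 s old and still young. I multiply that reading by 3, take off the young yield, and the mean of the two older portions, 5.55 %, is the late portion yield. This is a reading with a scatter of about 0.87 percentage points. The same subtraction at 40.0 s gives 9.90 %, with a scatter of about 1.7 points, so these readings do not date the fall.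

Could a shortage of X cause the fall? If each G took up one X, the oak flask at 80.0 s would have used 19.4 % of its X, yet the yield is down by more than that, 38.3 %. I therefore read the fall as a loss that runs by the clock, and I take X to be no part of G. This is a bet, since oak shows one charge.

The five flasks keep the 30 s spacing. At 2.5 min their youngest portion is 90.0 s old, older than the portions behind the late yield. On this bet the end value is the mean yield of the portions, and the charge does not enter it. I expect a flat row near 5.55 %, or somewhat below if the loss continues. In the east flask that means 0.167 M of G, more than the 0.100 M of X, which needs my bet to hold.

The forecast gives 8.3 % down to 2.5 %, falls all the way, on this ground: “G is limited by X at 0.10 M, so G as a percent of D must fall as D rises”.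

The flasks end at 6.01 %, 6.03 %, 6.08 %, 6.16 % and 6.26 %, so the row hardly changes.

    D ⇌ L (K = 2.90, k = 0.540 s⁻¹)
    D ⇌ E (K = 2.90, k = 0.0460 s⁻¹)
    D ⇌ G (K = 0.480, k = 0.430 s⁻¹)
    D + X → Z (k = 0.0340 M⁻¹ s⁻¹)
    G → Q (k = 0.00440 s⁻¹)

In the west flask D has a forward half-life of 1.3 s towards L at 0.0658 min and 3.4 min by the step with X, while D and E relax with a half-life of 0.187 min, shorter than the 30 s between portions. On the east flask the late portion yield gives 0.167 M and the flask holds 0.188 M of G, above the 0.100 M of X charged, with 14 % of that X left.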